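**Plan**

- Retrosynthesis cuts, in order: the O–benzyl bond on the phenol (last step); the C5–C6 bond of the tridecane chain, into two primary alkyl radicals that each come from a carboxylic acid (nonanoic acid and a (5R)-5-acetoxy-6-arylhexanoic acid, both as N-hydroxyphthalimide esters); the aryl–C1 bond, into an aryl Grignard reagent and (R)-1,2-epoxy-5-hexene.
- Forward: benzyl-protected aryl bromide → epoxide opening (aryl–C1) → acetate → terminal alkene to CO2H → redox-active ester → Ni-electrocatalytic doubly decarboxylative coupling with the nonanoate ester (C5–C6) → hydrogenolysis. No ring is formed; the benzene ring is bought.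
- Enabling feature: C5–C6 is an unfunctionalised CH2–CH2 link of the unbranched chain, three methylenes from the acetoxy carbon C2. Both halves are therefore primary radicals and the carboxyl helpers leave as CO2. The electron-rich 3-hydroxy-5-methoxyphenyl ring calls for a cathodic (reductive) coupling rather than an anodic one, and for a benzyl mask on its OH.
- Stereochemistry: the single stereocentre C2 (R) is bought with (R)-1,2-epoxy-5-hexene; the aryl nucleophile attacks the CH2 terminus and no later step touches C2.

Key step: step 8

Remark: the target stereocentre is read as R (O > CH2Ar > undecyl > H), and the priority order O > C1 > C3 > H is the same in every intermediate, so all carry the descriptor R.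

**Route**

Step 1
Reactants: 1 3-bromo-5-methoxyphenol
Product: 2 1-(benzyloxy)-3-bromo-5-methoxybenzene
Conditions: BnBr, K2CO3, acetone, reflux
Reagents that add atoms: benzyl bromide, BrCc1ccccc1
Why: Williamson ether synthesis on the phenoxide; the benzyl ether masks the acidic phenol through the Grignard, active-ester and electroreductive steps and is later removed by neutral hydrogenolysis that spares the acetate.

Step 2
Reactants: 2 1-(benzyloxy)-3-bromo-5-methoxybenzene; 3 (R)-1,2-epoxy-5-hexene
Product: 5 (2R)-1-[3-(benzyloxy)-5-methoxyphenyl]hex-5-en-2-ol, via arylmagnesium bromide 4 (not isolated)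
Conditions: Mg, I2 (cat.), THF, reflux; then CuI (10 mol%), 3, THF, −30 to 0 °C; aq NH4Cl
Reagents that add atoms: none
Why: Copper-catalysed Grignard opening of a monosubstituted epoxide should proceed by SN2 attack at the unsubstituted CH2, forming the aryl–C1 bond; the stereocentre of 3 is not the site of attack, so its (R) configuration is carried over unchanged and becomes C2 of the target.

Step 3
Reactants: 5 (2R)-1-[3-(benzyloxy)-5-methoxyphenyl]hex-5-en-2-ol
Product: 6 (2R)-1-[3-(benzyloxy)-5-methoxyphenyl]hex-5-en-2-yl acetate
Conditions: Ac2O, pyridine, DMAP (cat.), CH2Cl2, 0 °C to rt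
Reagents that add atoms: acetic anhydride, CC(=O)OC(C)=O
Why: DMAP-catalysed O-acylation of a secondary alcohol; the C–O bond at C2 is not broken, so the configuration is retained.

Step 4
Reactants: 6 (2R)-1-[3-(benzyloxy)-5-methoxyphenyl]hex-5-en-2-yl acetate
Product: 8 (2R)-1-[3-(benzyloxy)-5-methoxyphenyl]-6-hydroxyhexan-2-yl acetate, via B-alkyl-9-BBN adduct 7 (not isolated)
Conditions: 9-BBN (1.3 equiv), THF, 0 °C to rt; then aq NaOAc, 30% H2O2, 0 °C to rt
Reagents that add atoms: hydrogen peroxide, OO
Why: Anti-Markovnikov hydroboration–oxidation of the terminal alkene; 9-BBN does not reduce the acetate at room temperature and the acetate-buffered peroxide work-up should avoid saponification.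

Step 5
Reactants: 8 (2R)-1-[3-(benzyloxy)-5-methoxyphenyl]-6-hydroxyhexan-2-yl acetate
Product: 10 (5R)-5-acetoxy-6-[3-(benzyloxy)-5-methoxyphenyl]hexanoic acid, via aldehyde 9 (not isolated)
Conditions: TEMPO (20 mol%), PhI(OAc)2 (2.2 equiv), MeCN/H2O 1:1, rt
Reagents that add atoms: water, O
Why: TEMPO/PhI(OAc)2 oxidation of a primary alcohol to the aldehyde, whose hydrate is oxidised again to the acid; the near-neutral medium should leave the acetate, the benzyl ether and the remote stereocentre untouched.

Step 6
Reactants: 10 (5R)-5-acetoxy-6-[3-(benzyloxy)-5-methoxyphenyl]hexanoic acid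
Product: 11 1,3-dioxoisoindolin-2-yl (5R)-5-acetoxy-6-[3-(benzyloxy)-5-methoxyphenyl]hexanoate
Conditions: N-hydroxyphthalimide (1.1 equiv), DIC (1.1 equiv), DMAP (10 mol%), CH2Cl2, rt
Reagents that add atoms: N-hydroxyphthalimide, O=C1c2ccccc2C(=O)N1O
Why: Carbodiimide (Steglich-type) esterification gives the redox-active N-acyloxyphthalimide, which turns the carboxyl group into a traceless radical precursor.

Step 7
Reactants: 12 nonanoic acid
Product: 13 1,3-dioxoisoindolin-2-yl nonanoate
Conditions: N-hydroxyphthalimide (1.05 equiv), DIC (1.05 equiv), DMAP (10 mol%), CH2Cl2, rt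
Reagents that add atoms: N-hydroxyphthalimide, O=C1c2ccccc2C(=O)N1O
Why: The same carbodiimide esterification converts the commodity fatty acid into the n-octyl radical precursor.

Step 8
Reactants: 11 1,3-dioxoisoindolin-2-yl (5R)-5-acetoxy-6-[3-(benzyloxy)-5-methoxyphenyl]hexanoate; 13 1,3-dioxoisoindolin-2-yl nonanoate (3 equiv)
Product: 14 (2R)-1-[3-(benzyloxy)-5-methoxyphenyl]tridecan-2-yl acetate
Conditions: NiCl2·6H2O (20 mol%), 2,2′:6′,2″-terpyridine-type ligand (20 mol%), AgNO3 (0.3 equiv), NaI, NMP, Mg(+)/RVC(−), constant current, rt
Reagents that add atoms: none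
Why: Cathodically generated low-valent nickel (on a silver-nanoparticle-coated cathode) should transfer single electrons to both N-acyloxyphthalimides, which fragment with loss of CO2 and phthalimide anion to the primary radicals n-octyl (from 13) and 4-acetoxy-5-arylpentyl (from 11); the nickel centre captures one radical after the other and reductive elimination from the dialkylnickel species forges the C5–C6 bond, while the Mg anode supplies the electrons. The closest known reaction type is the Ni-electrocatalytic doubly decarboxylative C(sp3)–C(sp3) cross-coupling of two redox-active esters, the reductive counterpart of a mixed Kolbe electrolysis, which is established for primary–primary couplings. No ring is closed and no stereocentre is formed; C2 lies three carbons from the radical centre, never becomes sp2 or a radical, and so should keep its (R) configuration. The selectivity needed is cross- over homo-coupling, secured by using the cheap ester 13 in threefold excess so that 11 is consumed mainly by cross-coupling and the hydrocarbon dimer of 13 is removed as a non-polar fraction. Chemoselectivity rests on the reductive manifold, which should leave the easily oxidised 1,3-dioxygenated benzene ring, the benzyl ether and the acetate untouched, whereas an anodic Kolbe coupling would risk oxidising that ring.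

Step 9
Reactants: 14 (2R)-1-[3-(benzyloxy)-5-methoxyphenyl]tridecan-2-yl acetate
Product: 15 (2R)-1-(3-hydroxy-5-methoxyphenyl)tridecan-2-yl acetate
Conditions: H2 (1 atm), 10% Pd/C, EtOAc, rt
Reagents that add atoms: none
Why: Hydrogenolysis of the benzyl aryl ether frees the phenol under neutral conditions; the acetate sits on a homobenzylic carbon and should not be cleaved, and C2 is not affected.

**Compound list**

1 | 3-bromo-5-methoxyphenol | COc1cc(O)cc(Br)c1 | starting material
2 | 1-(benzyloxy)-3-bromo-5-methoxybenzene | COc1cc(Br)cc(OCc2ccccc2)c1 | intermediate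
3 | (R)-1,2-epoxy-5-hexene, (2R)-2-(but-3-en-1-yl)oxirane | C=CCC[C@@H]1CO1 | starting material
4 | [3-(benzyloxy)-5-methoxyphenyl]magnesium bromide | COc1cc([Mg]Br)cc(OCc2ccccc2)c1 | intermediate (not isolated)
5 | (2R)-1-[3-(benzyloxy)-5-methoxyphenyl]hex-5-en-2-ol | C=CCC[C@H](Cc1cc(OCc2ccccc2)cc(OC)c1)O | intermediate
6 | (2R)-1-[3-(benzyloxy)-5-methoxyphenyl]hex-5-en-2-yl acetate | C=CCC[C@H](Cc1cc(OCc2ccccc2)cc(OC)c1)OC(C)=O | intermediate
7 | (2R)-1-[3-(benzyloxy)-5-methoxyphenyl]-6-(9-borabicyclo[3.3.1]nonan-9-yl)hexan-2-yl acetate | C1CCC2CCCC1B2CCCC[C@H](Cc1cc(OCc2ccccc2)cc(OC)c1)OC(C)=O | intermediate (not isolated)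
8 | (2R)-1-[3-(benzyloxy)-5-methoxyphenyl]-6-hydroxyhexan-2-yl acetate | OCCCC[C@H](Cc1cc(OCc2ccccc2)cc(OC)c1)OC(C)=O | intermediate
9 | (2R)-1-[3-(benzyloxy)-5-methoxyphenyl]-6-oxohexan-2-yl acetate | O=CCCC[C@H](Cc1cc(OCc2ccccc2)cc(OC)c1)OC(C)=O | intermediate (not isolated)
10 | (5R)-5-acetoxy-6-[3-(benzyloxy)-5-methoxyphenyl]hexanoic acid | OC(=O)CCC[C@H](Cc1cc(OCc2ccccc2)cc(OC)c1)OC(C)=O | intermediate
11 | 1,3-dioxoisoindolin-2-yl (5R)-5-acetoxy-6-[3-(benzyloxy)-5-methoxyphenyl]hexanoate | O=C(CCC[C@H](Cc1cc(OCc2ccccc2)cc(OC)c1)OC(C)=O)ON1C(=O)c2ccccc2C1=O | intermediate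
12 | nonanoic acid | CCCCCCCCC(=O)O | starting material
13 | 1,3-dioxoisoindolin-2-yl nonanoate | CCCCCCCCC(=O)ON1C(=O)c2ccccc2C1=O | intermediate
14 | (2R)-1-[3-(benzyloxy)-5-methoxyphenyl]tridecan-2-yl acetate | CCCCCCCCCCC[C@H](Cc1cc(OCc2ccccc2)cc(OC)c1)OC(C)=O | intermediate
15 | (2R)-1-(3-hydroxy-5-methoxyphenyl)tridecan-2-yl acetate | CCCCCCCCCCC[C@H](Cc1cc(O)cc(OC)c1)OC(C)=O | target

**Step count and risks**

Total step count: 9. Longest linear sequence: 8 (steps 1–6, 8, 9); step 7 is a one-step side branch.

Steps most likely to fail:

1. Step 8. The two radicals may be captured without discrimination, so that homo-coupling of each ester dominates, or they may be reduced to the alkanes before the C–C bond forms. The fallback sets out from 6 and gives up decarboxylation altogether. Olefin cross-metathesis of 6 with excess 1-nonene (Grubbs II catalyst, CH2Cl2, 40 °C) should give (2R)-1-[3-(benzyloxy)-5-methoxyphenyl]tridec-5-en-2-yl acetate F1 as an E/Z mixture. One hydrogenation (H2, Pd/C, EtOAc) would then saturate the alkene and cleave the benzyl ether together, coming back to the route at the target 15.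

2. Step 2. Bromide from the magnesium salts may open the epoxide faster than the aryl group is transferred (bromohydrin formation), or the epoxide may rearrange under Lewis acid, so that the only stereocentre-bearing intermediate is formed inefficiently. The fallback sets out from 4 and takes the stereocentre from a kinetic resolution instead of from 3. Allylation of 4 with allyl bromide should give 1-allyl-3-(benzyloxy)-5-methoxybenzene F2. Epoxidation with mCPBA gives racemic 2-[3-(benzyloxy)-5-methoxybenzyl]oxirane F3. Hydrolytic kinetic resolution with a chiral (salen)Co(III) acetate catalyst and 0.55 equiv of water (the S,S catalyst is expected, by analogy with simple terminal epoxides) should leave (S)-2-[3-(benzyloxy)-5-methoxybenzyl]oxirane F4. Opening of F4 at its CH2 terminus with the far more reactive allylmagnesium chloride (CuI cat., THF, −30 °C) comes back to the route at 5.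

3. Step 4. The C2 acetate may be lost by saponification during the peroxide work-up or partly reduced by the borane, giving diol mixtures. The fallback sets out from 6 and uses neither borane nor peroxide. An aldehyde-selective (anti-Markovnikov) Wacker oxidation (PdCl2(PhCN)2, CuCl2, AgNO2, t-BuOH/MeNO2, O2) should give aldehyde 9, here isolated. Pinnick oxidation (NaClO2, NaH2PO4, 2-methyl-2-butene, t-BuOH/H2O) then comes back to the route at acid 10. This fallback makes no compound outside the list (F0).

**Further compounds**

F1 | step 8 | (2R,5E)-1-[3-(benzyloxy)-5-methoxyphenyl]tridec-5-en-2-yl acetate (formed together with its 5Z isomer) | CCCCCCC/C=C/CC[C@H](Cc1cc(OCc2ccccc2)cc(OC)c1)OC(C)=O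
F2 | step 2 | 1-allyl-3-(benzyloxy)-5-methoxybenzene | C=CCc1cc(OCc2ccccc2)cc(OC)c1
F3 | step 2 | racemic 2-[3-(benzyloxy)-5-methoxybenzyl]oxirane | C1OC1Cc1cc(OCc2ccccc2)cc(OC)c1
F4 | step 2 | (S)-2-[3-(benzyloxy)-5-methoxybenzyl]oxirane | C1[C@H](Cc2cc(OCc3ccccc3)cc(OC)c2)O1
F0 | step 4 | none | none
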